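## Retrosynthetic overview

1. The last C–O bond is a Yamaguchi ester union of acid 22 (cyclohexenyl half) with the primary hydroxyl of diol lactone 51 (bicyclic half); the tert-butyl ester and silyl ethers come off at the end.
2. The key C–C bond of each 2-(hydroxymethyl)acrylate (CH=C) comes from an intermolecular aldol addition of a 3-hydroxypropanoate dianion to a ring aldehyde (15 + 16; 43 + 44), followed by β-elimination to the (E)-alkene.
3. Bicyclic half: the ε-lactone is closed last from hydroxy acid 48; the C1 carbinol comes from ketone 36; C4/C4a/C8a come from an auxiliary-controlled Diels–Alder reaction (25 + 29), with iodolactonisation placing oxygen at C1.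
4. Cyclohexenyl half: an auxiliary-controlled Diels–Alder reaction (5 + 8) sets the cis C1'/C6' pair; the acyl group is then converted to isopropyl.
5. Ring order: cyclohexene of the acid half (step 4); cyclohexane of the lactone half (step 18); temporary bridged γ-lactone (step 20); temporary fused γ-lactone (step 30); seven-membered lactone (step 32).

Assumption: the structure is taken exactly as in the given SMILES; TBS = tert-butyldimethylsilyl, TBDPS = tert-butyldiphenylsilyl; lactone-half locants are C1 (carbinol), C4 (i-Pr), C4a/C8a (ring fusion), C5=C6, C7 (OCH2), C8 (lactone C=O), C11 (CH2O-acyl), with primed locants for the acid half.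

## Route

### Fragment A (acid 22)

Step 1
Reactants: 1 2-bromoprop-2-en-1-ol
Product: 2 [(2-bromoprop-2-en-1-yl)oxy](tert-butyl)diphenylsilane
Conditions: t-BuPh2SiCl, imidazole, DMF, 0 °C → rt
Reagents that add atoms: tert-butyl(chloro)diphenylsilane, CC(C)(C)[Si](Cl)(c1ccccc1)c1ccccc1
Why: Standard silyl ether formation on a primary alcohol; no stereocentre is involved.

Step 2
Reactants: 3 tert-butyldimethyl(prop-2-yn-1-yloxy)silane + 2 [(2-bromoprop-2-en-1-yl)oxy](tert-butyl)diphenylsilane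
Product: 5 (3E)-5-(TBSO)-2-methylidene-1-(TBDPSO)pent-3-ene, via alkenyl catecholboronate 4 (not isolated)
Conditions: catecholborane, neat, 70 °C; then 2, Pd(PPh3)4 (3 mol %), 2 M aq. NaOH, THF, 65 °C
Reagents that add atoms: none
Why: Syn hydroboration of the terminal alkyne gives the (E)-alkenylboronate and the Suzuki–Miyaura coupling proceeds with retention, fixing the (E)-diene.

Step 3
Reactants: 6 (4S)-4-benzyl-1,3-oxazolidin-2-one + 7 prop-2-enoyl chloride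
Product: 8 (4S)-4-benzyl-3-(prop-2-enoyl)-1,3-oxazolidin-2-one
Conditions: Et3N, LiCl, THF, –20 °C → rt
Reagents that add atoms: none
Why: N-acylation of the oxazolidinone gives the Evans acrylimide dienophile.

Step 4
Reactants: 5 (3E)-5-(TBSO)-2-methylidene-1-(TBDPSO)pent-3-ene + 8 (4S)-4-benzyl-3-(prop-2-enoyl)-1,3-oxazolidin-2-one
Product: 9 (4S)-4-benzyl-3-{[(1R,2S)-2-(TBSO-methyl)-4-(TBDPSO-methyl)cyclohex-3-en-1-yl]carbonyl}-1,3-oxazolidin-2-one
Conditions: Et2AlCl (1.4 equiv), CH2Cl2, –78 °C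
Reagents that add atoms: none
Why: Evans auxiliary Diels–Alder reaction: the Et2AlCl-chelated s-cis imide is attacked on the face anti to benzyl (Cα-Si), and the endo, "ortho/para" mode of the 1,3-disubstituted diene places the CH2OTBS carbon cis to the acyl group, setting both ring stereocentres.

Step 5
Reactants: 9 (4S)-4-benzyl-3-{[(1R,2S)-2-(TBSO-methyl)-4-(TBDPSO-methyl)cyclohex-3-en-1-yl]carbonyl}-1,3-oxazolidin-2-one
Product: 10 (1R,2S)-N-methoxy-N-methyl-2-(TBSO-methyl)-4-(TBDPSO-methyl)cyclohex-3-ene-1-carboxamide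
Conditions: AlMe3, MeONHMe·HCl, CH2Cl2, 0 °C → rt
Reagents that add atoms: N,O-dimethylhydroxylamine hydrochloride, CNOC.Cl
Why: Weinreb transamidation with the aluminium amide cleaves the auxiliary without epimerising the α-centre.

Step 6
Reactants: 10 (1R,2S)-N-methoxy-N-methyl-2-(TBSO-methyl)-4-(TBDPSO-methyl)cyclohex-3-ene-1-carboxamide
Product: 11 1-[(1R,2S)-2-(TBSO-methyl)-4-(TBDPSO-methyl)cyclohex-3-en-1-yl]ethan-1-one
Conditions: MeMgBr, THF, 0 °C
Reagents that add atoms: methylmagnesium bromide, C[Mg]Br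
Why: Grignard addition to a Weinreb amide stops at the ketone because the chelated tetrahedral adduct survives until work-up.

Step 7
Reactants: 11 1-[(1R,2S)-2-(TBSO-methyl)-4-(TBDPSO-methyl)cyclohex-3-en-1-yl]ethan-1-one
Product: 12 (3S,4R)-3-(TBSO-methyl)-4-(prop-1-en-2-yl)-1-(TBDPSO-methyl)cyclohex-1-ene
Conditions: Zn, CH2Br2, TiCl4, THF/CH2Cl2, 0 °C → rt
Reagents that add atoms: dibromomethane, BrCBr
Why: Lombardo methylenation is non-basic, so the epimerisable centre next to the ketone (cis to its neighbour) is not touched.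

Step 8
Reactants: 12 (3S,4R)-3-(TBSO-methyl)-4-(prop-1-en-2-yl)-1-(TBDPSO-methyl)cyclohex-1-ene
Product: 13 (3R,4S)-3-(TBSO-methyl)-4-(propan-2-yl)-1-(TBDPSO-methyl)cyclohex-1-ene
Conditions: H2 (1 atm), RhCl(PPh3)3 (5 mol %), benzene/EtOH, rt
Reagents that add atoms: none
Why: Homogeneous hydrogenation with RhCl(PPh3)3 reduces the 1,1-disubstituted alkene and leaves the trisubstituted ring alkene (the descriptors change by CIP priority only).

Step 9
Reactants: 13 (3R,4S)-3-(TBSO-methyl)-4-(propan-2-yl)-1-(TBDPSO-methyl)cyclohex-1-ene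
Product: 14 [(1R,6S)-6-(propan-2-yl)-3-(TBDPSO-methyl)cyclohex-2-en-1-yl]methanol
Conditions: PPTS (cat.), MeOH, rt
Reagents that add atoms: none
Why: Acid-catalysed methanolysis removes the primary TBS ether much faster than the TBDPS ether.

Step 10
Reactants: 14 [(1R,6S)-6-(propan-2-yl)-3-(TBDPSO-methyl)cyclohex-2-en-1-yl]methanol
Product: 15 (1R,6S)-6-(propan-2-yl)-3-(TBDPSO-methyl)cyclohex-2-ene-1-carbaldehyde
Conditions: Dess–Martin periodinane, NaHCO3, CH2Cl2, 0 °C; used crude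
Reagents that add atoms: none
Why: Buffered Dess–Martin oxidation is base-free, so the β,γ-unsaturated aldehyde neither epimerises nor moves into conjugation.

Step 11
Reactants: 15 (1R,6S)-6-(propan-2-yl)-3-(TBDPSO-methyl)cyclohex-2-ene-1-carbaldehyde + 16 methyl 3-hydroxypropanoate
Product: 18 methyl 3-hydroxy-2-(hydroxymethyl)-3-[(1R,6S)-6-(propan-2-yl)-3-(TBDPSO-methyl)cyclohex-2-en-1-yl]propanoate (epimer mixture at C2/C3), via dilithium dianion 17 (not isolated)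
Conditions: 16 (2.5 equiv), LiN(i-Pr)2 (2.1 equiv per 16), THF, –78 → –40 °C; then 15, –78 °C; AcOH
Reagents that add atoms: none
Why: Intermolecular aldol addition of a Fráter–Seebach-type dianion (its β-alkoxide cannot eliminate) is faster at –78 °C than enolisation of the aldehyde; the two new centres are removed in step 13.

Step 12
Reactants: 18 methyl 3-hydroxy-2-(hydroxymethyl)-3-[(1R,6S)-6-(propan-2-yl)-3-(TBDPSO-methyl)cyclohex-2-en-1-yl]propanoate
Product: 19 methyl 3-hydroxy-2-(TBSO-methyl)-3-[(1R,6S)-6-(propan-2-yl)-3-(TBDPSO-methyl)cyclohex-2-en-1-yl]propanoate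
Conditions: t-BuMe2SiCl, imidazole, CH2Cl2, 0 °C
Reagents that add atoms: tert-butyl(chloro)dimethylsilane, CC(C)(C)[Si](C)(C)Cl
Why: Silylation is selective for the primary hydroxyl over the hindered secondary one.

Step 13
Reactants: 19 methyl 3-hydroxy-2-(TBSO-methyl)-3-[(1R,6S)-6-(propan-2-yl)-3-(TBDPSO-methyl)cyclohex-2-en-1-yl]propanoate
Product: 21 methyl (2E)-2-(TBSO-methyl)-3-[(1R,6S)-6-(propan-2-yl)-3-(TBDPSO-methyl)cyclohex-2-en-1-yl]prop-2-enoate, via mesylate 20 (not isolated)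
Conditions: MsCl, Et3N, CH2Cl2, 0 °C; then DBU, rt
Reagents that add atoms: none
Why: Mesylation and E1cB elimination give the thermodynamically preferred (E)-enoate (ester trans to the ring) from either aldol epimer.

Step 14
Reactants: 21 methyl (2E)-2-(TBSO-methyl)-3-[(1R,6S)-6-(propan-2-yl)-3-(TBDPSO-methyl)cyclohex-2-en-1-yl]prop-2-enoate
Product: 22 (2E)-2-(TBSO-methyl)-3-[(1R,6S)-6-(propan-2-yl)-3-(TBDPSO-methyl)cyclohex-2-en-1-yl]prop-2-enoic acid
Conditions: LiOH, THF/MeOH/H2O, rt; then 1 M HCl to pH 4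
Reagents that add atoms: lithium hydroxide, [Li+].[OH-]
Why: Saponification of the hindered enoate; silyl ethers and the skipped diene tolerate aqueous LiOH at rt.

### Fragment B (diol lactone 51)

Step 15
Reactants: 23 penta-1,4-dien-3-ol
Product: 24 (2E)-penta-2,4-dien-1-ol
Conditions: 1% aq. H2SO4, rt
Reagents that add atoms: water, O
Why: Acid-catalysed allylic transposition through the pentadienyl cation gives the conjugated primary (E)-dienol.

Step 16
Reactants: 24 (2E)-penta-2,4-dien-1-ol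
Product: 25 tert-butyl[(2E)-penta-2,4-dien-1-yloxy]diphenylsilane
Conditions: t-BuPh2SiCl, imidazole, DMF, 0 °C → rt
Reagents that add atoms: tert-butyl(chloro)diphenylsilane, CC(C)(C)[Si](Cl)(c1ccccc1)c1ccccc1
Why: Silyl ether formation; the bulky, weakly Lewis-basic TBDPS ether tolerates the Lewis acid of step 18.

Step 17
Reactants: 26 (2E)-4-methylpent-2-enoic acid + 27 (4R)-4-benzyl-1,3-oxazolidin-2-one
Product: 29 (4R)-4-benzyl-3-[(2E)-4-methylpent-2-enoyl]-1,3-oxazolidin-2-one, via mixed pivalic anhydride 28 (not isolated)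
Conditions: t-BuCOCl, Et3N, THF, –20 °C; then 27, LiCl, rt
Reagents that add atoms: none
Why: Mixed-anhydride N-acylation (LiCl/Et3N) gives the (E)-enoyl imide without alkene isomerisation.

Step 18
Reactants: 25 tert-butyl[(2E)-penta-2,4-dien-1-yloxy]diphenylsilane + 29 (4R)-4-benzyl-3-[(2E)-4-methylpent-2-enoyl]-1,3-oxazolidin-2-one
Product: 30 (4R)-4-benzyl-3-{[(1S,2R,6S)-6-(propan-2-yl)-2-(TBDPSO-methyl)cyclohex-3-en-1-yl]carbonyl}-1,3-oxazolidin-2-one
Conditions: Et2AlCl (1.5 equiv), 25 (3 equiv), CH2Cl2, –30 → 0 °C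
Reagents that add atoms: none
Why: Evans auxiliary Diels–Alder reaction: attack on the Cα-Re face of the chelated (R)-imide sets C4a, the (E)-dienophile geometry puts i-Pr (C4) trans to the acyl group, and the endo/"ortho" mode puts the C8a CH2OTBDPS cis to it.

Step 19
Reactants: 30 (4R)-4-benzyl-3-{[(1S,2R,6S)-6-(propan-2-yl)-2-(TBDPSO-methyl)cyclohex-3-en-1-yl]carbonyl}-1,3-oxazolidin-2-one
Product: 31 (1S,2R,6S)-6-(propan-2-yl)-2-(TBDPSO-methyl)cyclohex-3-ene-1-carboxylic acid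
Conditions: LiOH, H2O2, THF/H2O, 0 °C; then Na2SO3; HCl to pH 3
Reagents that add atoms: hydrogen peroxide (as LiOOH), OO
Why: Hydroperoxide hydrolysis cleaves the exocyclic imide carbonyl selectively and without epimerisation.

Step 20
Reactants: 31 (1S,2R,6S)-6-(propan-2-yl)-2-(TBDPSO-methyl)cyclohex-3-ene-1-carboxylic acid
Product: 32 4-iodo-2-(propan-2-yl)-8-(TBDPSO-methyl)-6-oxabicyclo[3.2.1]octan-7-one (ring O cis to the carbonyl bridge; iodine trans to ring O; other centres as in 31)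
Conditions: I2, KI, NaHCO3, THF/H2O, 0 °C → rt, dark
Reagents that add atoms: iodine, II
Why: Iodolactonisation: the carboxylate opens the iodonium ion at the γ-carbon in a 5-exo manner, which places oxygen regioselectively at C1 on the face of the carboxyl group, with iodide anti.

Step 21
Reactants: 32 4-iodo-2-(propan-2-yl)-8-(TBDPSO-methyl)-6-oxabicyclo[3.2.1]octan-7-one
Product: 33 2-(propan-2-yl)-8-(TBDPSO-methyl)-6-oxabicyclo[3.2.1]octan-7-one (configuration as in 32)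
Conditions: Bu3SnH, AIBN (cat.), toluene, 80 °C
Reagents that add atoms: none
Why: Radical deiodination removes the halogen without touching the lactone or the stereocentres.

Step 22
Reactants: 33 2-(propan-2-yl)-8-(TBDPSO-methyl)-6-oxabicyclo[3.2.1]octan-7-one
Product: 34 2-(propan-2-yl)-8-(TBDPSO-methyl)-6-oxabicyclo[3.2.1]octan-7-ol (lactol; anomer mixture)
Conditions: i-Bu2AlH, CH2Cl2, –78 °C
Reagents that add atoms: none
Why: Low-temperature hydride half-reduction of a lactone stops at the lactol.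

Step 23
Reactants: 34 2-(propan-2-yl)-8-(TBDPSO-methyl)-6-oxabicyclo[3.2.1]octan-7-ol
Product: 35 (1R,2R,3S,4S)-3-ethenyl-4-(propan-2-yl)-2-(TBDPSO-methyl)cyclohexan-1-ol
Conditions: Ph3PCH3Br, KOt-Bu (3 equiv each), THF, 0 °C → rt
Reagents that add atoms: methyltriphenylphosphonium bromide, C[P+](c1ccccc1)(c1ccccc1)c1ccccc1.[Br-]
Why: Wittig methylenation of the open hydroxy-aldehyde form of the lactol stores C5 as an inert vinyl group and frees the C1 hydroxyl.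

Step 24
Reactants: 35 (1R,2R,3S,4S)-3-ethenyl-4-(propan-2-yl)-2-(TBDPSO-methyl)cyclohexan-1-ol
Product: 36 (2R,3S,4S)-3-ethenyl-4-(propan-2-yl)-2-(TBDPSO-methyl)cyclohexan-1-one
Conditions: Dess–Martin periodinane, NaHCO3, CH2Cl2, rt
Reagents that add atoms: none
Why: Neutral Dess–Martin oxidation gives the ketone without epimerising the adjacent C8a centre.

Step 25
Reactants: 36 (2R,3S,4S)-3-ethenyl-4-(propan-2-yl)-2-(TBDPSO-methyl)cyclohexan-1-one
Product: 38 (1R,2R,3S,4S)-3-ethenyl-1-(hydroxymethyl)-4-(propan-2-yl)-2-(TBDPSO-methyl)cyclohexan-1-ol, via β-hydroxysilane 37 (not isolated)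
Conditions: ClCH2SiMe2(Oi-Pr), Mg, THF; then 36, 0 °C → rt; then H2O2 (30%), KF, KHCO3, MeOH/THF, rt
Reagents that add atoms: (chloromethyl)dimethyl(propan-2-yloxy)silane, CC(C)O[Si](C)(C)CCl; hydrogen peroxide, OO
Why: Tamao nucleophilic hydroxymethylation (Grignard addition, then Tamao–Fleming oxidation): the Grignard adds to the carbonyl face anti to the adjacent C8a substituent, so the tertiary OH ends cis to that substituent and C1 is set.

Step 26
Reactants: 38 (1R,2R,3S,4S)-3-ethenyl-1-(hydroxymethyl)-4-(propan-2-yl)-2-(TBDPSO-methyl)cyclohexan-1-ol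
Product: 39 (5R,6R,7S,8S)-7-ethenyl-2,2-dimethyl-8-(propan-2-yl)-6-(TBDPSO-methyl)-1,3-dioxaspiro[4.5]decane
Conditions: Me2C(OMe)2, PPTS (cat.), acetone, rt
Reagents that add atoms: 2,2-dimethoxypropane, COC(C)(C)OC
Why: Acetonide formation protects the tertiary and primary hydroxyls together, which also blocks any retro-aldol pathway later.

Step 27
Reactants: 39 (5R,6R,7S,8S)-7-ethenyl-2,2-dimethyl-8-(propan-2-yl)-6-(TBDPSO-methyl)-1,3-dioxaspiro[4.5]decane
Product: 40 [(5R,6R,7S,8S)-7-ethenyl-2,2-dimethyl-8-(propan-2-yl)-1,3-dioxaspiro[4.5]decan-6-yl]methanol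
Conditions: Bu4NF, THF, rt
Reagents that add atoms: none
Why: Fluoride desilylation; the neighbouring group is an inert vinyl, so the freed alcohol cannot lactonise.

Step 28
Reactants: 40 [(5R,6R,7S,8S)-7-ethenyl-2,2-dimethyl-8-(propan-2-yl)-1,3-dioxaspiro[4.5]decan-6-yl]methanol
Product: 41 (5R,6S,7S,8S)-7-ethenyl-2,2-dimethyl-8-(propan-2-yl)-1,3-dioxaspiro[4.5]decane-6-carboxylic acid
Conditions: TEMPO (cat.), PhI(OAc)2 (2.2 equiv), MeCN/H2O, rt
Reagents that add atoms: water, O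
Why: Oxoammonium (TEMPO) oxidation takes the primary alcohol to the acid through the aldehyde hydrate without affecting the alkene or acetonide (the descriptor at C6 changes by priority only).

Step 29
Reactants: 41 (5R,6S,7S,8S)-7-ethenyl-2,2-dimethyl-8-(propan-2-yl)-1,3-dioxaspiro[4.5]decane-6-carboxylic acid
Product: 43 cis-fused hydroxy-γ-lactone (lactol form) of (5R,6S,7S,8S)-7-formyl-2,2-dimethyl-8-(propan-2-yl)-1,3-dioxaspiro[4.5]decane-6-carboxylic acid (anomer mixture), via ozonide 42 (not isolated)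
Conditions: O3, CH2Cl2, –78 °C; then PPh3, –78 °C → rt
Reagents that add atoms: ozone, [O-][O+]=O
Why: Ozonolysis unmasks the C5 aldehyde, which is trapped by the cis carboxyl group as a stable pseudo-acid.

Step 30
Reactants: 43 cis-fused hydroxy-γ-lactone of the 7-formyl-6-carboxylic acid + 44 tert-butyl 3-hydroxypropanoate
Product: 47 cis-fused γ-lactone of the aldol adduct (C8 carboxyl closed onto the new C5 oxygen; C5 bears CH(CH2OH)CO2t-Bu; epimer mixture at the two new centres), via dilithium dianion 45 (not isolated), via hydroxy acid 46 (not isolated)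
Conditions: 44 (3.2 equiv), LiN(i-Pr)2 (6.5 equiv), THF, –78 → –40 °C; then 43, –78 °C; AcOH; then PPTS (cat.), toluene, 40 °C
Reagents that add atoms: none
Why: Intermolecular aldol addition of the dianion to the ring-opened lactolate (carboxylate aldehyde); the resulting cis γ-hydroxy acid lactonises, which locks the C8a configuration and turns the C5 oxygen into a leaving group.

Step 31
Reactants: 47 cis-fused γ-lactone of the aldol adduct
Product: 48 (5R,6S,7R,8S)-7-[(1E)-3-tert-butoxy-2-(hydroxymethyl)-3-oxoprop-1-en-1-yl]-2,2-dimethyl-8-(propan-2-yl)-1,3-dioxaspiro[4.5]decane-6-carboxylic acid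
Conditions: DBU, CH2Cl2, rt; aq. citric acid
Reagents that add atoms: none
Why: E1cB β-elimination expels the lactone carboxylate and gives the thermodynamic (E)-enoate (ester trans to the ring, CH2OH cis), freeing the C8 acid.

Step 32
Reactants: 48 (5R,6S,7R,8S)-7-[(1E)-3-tert-butoxy-2-(hydroxymethyl)-3-oxoprop-1-en-1-yl]-2,2-dimethyl-8-(propan-2-yl)-1,3-dioxaspiro[4.5]decane-6-carboxylic acid
Product: 50 isopropylidene acetal of 51 (spiro-dioxolane on the 9-hydroxy/9-hydroxymethyl pair), via mixed anhydride 49 (not isolated)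
Conditions: 2-methyl-6-nitrobenzoic anhydride, DMAP, Et3N, CH2Cl2 (2 mM), rt
Reagents that add atoms: none
Why: Shiina lactonisation at rt closes the seven-membered ring without epimerising C8a; only the (E)-alkene with CH2OH cis to the ring can cyclise.

Step 33
Reactants: 50 isopropylidene acetal of 51
Product: 51 tert-butyl (5aR,6S,9R,9aS)-9-hydroxy-9-(hydroxymethyl)-1-oxo-6-(propan-2-yl)-1,3,5a,6,7,8,9,9a-octahydro-2-benzoxepine-4-carboxylate
Conditions: AcOH/H2O/THF (3:1:1), 40 °C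
Reagents that add atoms: none
Why: Mild acetal hydrolysis frees the diol; the tert-butyl ester and lactone survive aqueous acetic acid.

### Union and deprotection

Step 34
Reactants: 22 (2E)-2-(TBSO-methyl)-3-[(1R,6S)-6-(propan-2-yl)-3-(TBDPSO-methyl)cyclohex-2-en-1-yl]prop-2-enoic acid + 51 tert-butyl (5aR,6S,9R,9aS)-9-hydroxy-9-(hydroxymethyl)-1-oxo-6-(propan-2-yl)-1,3,5a,6,7,8,9,9a-octahydro-2-benzoxepine-4-carboxylate
Product: 53 tert-butyl (5aR,6S,9R,9aS)-9-hydroxy-9-({[(2E)-2-(TBSO-methyl)-3-[(1R,6S)-6-(propan-2-yl)-3-(TBDPSO-methyl)cyclohex-2-en-1-yl]prop-2-enoyl]oxy}methyl)-1-oxo-6-(propan-2-yl)-1,3,5a,6,7,8,9,9a-octahydro-2-benzoxepine-4-carboxylate, via mixed anhydride 52 (not isolated)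
Conditions: 2,4,6-trichlorobenzoyl chloride, Et3N, toluene, rt; then 51, DMAP, rt
Reagents that add atoms: none
Why: Yamaguchi esterification acylates the primary hydroxyl only; the tertiary hydroxyl is too hindered and the acid has no α-hydrogen to epimerise.

Step 35
Reactants: 53 fully protected ester
Product: 55 carboxylic acid of 53 with the tertiary hydroxyl as its trimethylsilyl ether, via trimethylsilyl ester 54 (not isolated)
Conditions: Me3SiOTf, 2,6-lutidine, CH2Cl2, 0 °C; pH 7 buffer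
Reagents that add atoms: trimethylsilyl trifluoromethanesulfonate, C[Si](C)(C)OS(=O)(=O)C(F)(F)F
Why: Silyl triflate-mediated cleavage of the tert-butyl ester (loss of isobutene, silyl ester hydrolysed on work-up) leaves the TBS/TBDPS ethers and both other esters intact.

Step 36
Reactants: 55 carboxylic acid with tertiary O-SiMe3
Product: 56 (5aR,6S,9R,9aS)-9-hydroxy-9-({[(2E)-2-(hydroxymethyl)-3-[(1R,6S)-3-(hydroxymethyl)-6-(propan-2-yl)cyclohex-2-en-1-yl]prop-2-enoyl]oxy}methyl)-1-oxo-6-(propan-2-yl)-1,3,5a,6,7,8,9,9a-octahydro-2-benzoxepine-4-carboxylic acid (target)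
Conditions: HF·pyridine, pyridine, THF, 0 °C → rt
Reagents that add atoms: none
Why: Buffered fluoride desilylation removes all three silyl groups under non-basic conditions, so no acyl migration, retro-aldol or lactone opening occurs.

## Compound list

1 | 2-bromoprop-2-en-1-ol | C=C(Br)CO | starting material
2 | [(2-bromoprop-2-en-1-yl)oxy](tert-butyl)diphenylsilane | C=C(Br)CO[Si](c1ccccc1)(c1ccccc1)C(C)(C)C | intermediate
3 | tert-butyldimethyl(prop-2-yn-1-yloxy)silane | C#CCO[Si](C)(C)C(C)(C)C | starting material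
4 | 2-[(1E)-3-(TBSO)prop-1-en-1-yl]-1,3,2-benzodioxaborole | CC(C)(C)[Si](C)(C)OC/C=C/B1Oc2ccccc2O1 | intermediate (not isolated)
5 | (3E)-5-(TBSO)-2-methylidene-1-(TBDPSO)pent-3-ene | C=C(CO[Si](c1ccccc1)(c1ccccc1)C(C)(C)C)/C=C/CO[Si](C)(C)C(C)(C)C | intermediate
6 | (4S)-4-benzyl-1,3-oxazolidin-2-one | O=C1N[C@@H](Cc2ccccc2)CO1 | starting material
7 | prop-2-enoyl chloride | C=CC(=O)Cl | starting material
8 | (4S)-4-benzyl-3-(prop-2-enoyl)-1,3-oxazolidin-2-one | C=CC(=O)N1[C@@H](Cc2ccccc2)COC1=O | intermediate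
9 | (4S)-4-benzyl-3-{[(1R,2S)-2-(TBSO-methyl)-4-(TBDPSO-methyl)cyclohex-3-en-1-yl]carbonyl}-1,3-oxazolidin-2-one | CC(C)(C)[Si](C)(C)OC[C@H]1C=C(CO[Si](c2ccccc2)(c2ccccc2)C(C)(C)C)CC[C@H]1C(=O)N1[C@@H](Cc2ccccc2)COC1=O | intermediate
10 | (1R,2S)-N-methoxy-N-methyl-2-(TBSO-methyl)-4-(TBDPSO-methyl)cyclohex-3-ene-1-carboxamide | CC(C)(C)[Si](C)(C)OC[C@H]1C=C(CO[Si](c2ccccc2)(c2ccccc2)C(C)(C)C)CC[C@H]1C(=O)N(C)OC | intermediate
11 | 1-[(1R,2S)-2-(TBSO-methyl)-4-(TBDPSO-methyl)cyclohex-3-en-1-yl]ethan-1-one | CC(C)(C)[Si](C)(C)OC[C@H]1C=C(CO[Si](c2ccccc2)(c2ccccc2)C(C)(C)C)CC[C@H]1C(C)=O | intermediate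
12 | (3S,4R)-3-(TBSO-methyl)-4-(prop-1-en-2-yl)-1-(TBDPSO-methyl)cyclohex-1-ene | CC(C)(C)[Si](C)(C)OC[C@H]1C=C(CO[Si](c2ccccc2)(c2ccccc2)C(C)(C)C)CC[C@H]1C(C)=C | intermediate
13 | (3R,4S)-3-(TBSO-methyl)-4-(propan-2-yl)-1-(TBDPSO-methyl)cyclohex-1-ene | CC(C)(C)[Si](C)(C)OC[C@H]1C=C(CO[Si](c2ccccc2)(c2ccccc2)C(C)(C)C)CC[C@H]1C(C)C | intermediate
14 | [(1R,6S)-6-(propan-2-yl)-3-(TBDPSO-methyl)cyclohex-2-en-1-yl]methanol | OC[C@H]1C=C(CO[Si](c2ccccc2)(c2ccccc2)C(C)(C)C)CC[C@H]1C(C)C | intermediate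
15 | (1R,6S)-6-(propan-2-yl)-3-(TBDPSO-methyl)cyclohex-2-ene-1-carbaldehyde | O=C[C@H]1C=C(CO[Si](c2ccccc2)(c2ccccc2)C(C)(C)C)CC[C@H]1C(C)C | intermediate
16 | methyl 3-hydroxypropanoate | COC(=O)CCO | starting material
17 | dilithium dianion of methyl 3-hydroxypropanoate (alkoxide ester enolate) | [Li+].[Li+].COC([O-])=CC[O-] | intermediate (not isolated)
18 | methyl 3-hydroxy-2-(hydroxymethyl)-3-[(1R,6S)-6-(propan-2-yl)-3-(TBDPSO-methyl)cyclohex-2-en-1-yl]propanoate (epimers at C2/C3) | COC(=O)C(CO)C(O)[C@H]1C=C(CO[Si](c2ccccc2)(c2ccccc2)C(C)(C)C)CC[C@H]1C(C)C | intermediate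
19 | methyl 3-hydroxy-2-(TBSO-methyl)-3-[(1R,6S)-6-(propan-2-yl)-3-(TBDPSO-methyl)cyclohex-2-en-1-yl]propanoate | COC(=O)C(CO[Si](C)(C)C(C)(C)C)C(O)[C@H]1C=C(CO[Si](c2ccccc2)(c2ccccc2)C(C)(C)C)CC[C@H]1C(C)C | intermediate
20 | methanesulfonate of 19 (at the secondary hydroxyl) | COC(=O)C(CO[Si](C)(C)C(C)(C)C)C(OS(C)(=O)=O)[C@H]1C=C(CO[Si](c2ccccc2)(c2ccccc2)C(C)(C)C)CC[C@H]1C(C)C | intermediate (not isolated)
21 | methyl (2E)-2-(TBSO-methyl)-3-[(1R,6S)-6-(propan-2-yl)-3-(TBDPSO-methyl)cyclohex-2-en-1-yl]prop-2-enoate | COC(=O)/C(=C/[C@H]1C=C(CO[Si](c2ccccc2)(c2ccccc2)C(C)(C)C)CC[C@H]1C(C)C)CO[Si](C)(C)C(C)(C)C | intermediate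
22 | (2E)-2-(TBSO-methyl)-3-[(1R,6S)-6-(propan-2-yl)-3-(TBDPSO-methyl)cyclohex-2-en-1-yl]prop-2-enoic acid | OC(=O)/C(=C/[C@H]1C=C(CO[Si](c2ccccc2)(c2ccccc2)C(C)(C)C)CC[C@H]1C(C)C)CO[Si](C)(C)C(C)(C)C | intermediate
23 | penta-1,4-dien-3-ol | C=CC(O)C=C | starting material
24 | (2E)-penta-2,4-dien-1-ol | OC/C=C/C=C | intermediate
25 | tert-butyl[(2E)-penta-2,4-dien-1-yloxy]diphenylsilane | C=C/C=C/CO[Si](c1ccccc1)(c1ccccc1)C(C)(C)C | intermediate
26 | (2E)-4-methylpent-2-enoic acid | CC(C)/C=C/C(=O)O | starting material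
27 | (4R)-4-benzyl-1,3-oxazolidin-2-one | O=C1N[C@H](Cc2ccccc2)CO1 | starting material
28 | (2E)-4-methylpent-2-enoic pivalic anhydride | CC(C)/C=C/C(=O)OC(=O)C(C)(C)C | intermediate (not isolated)
29 | (4R)-4-benzyl-3-[(2E)-4-methylpent-2-enoyl]-1,3-oxazolidin-2-one | CC(C)/C=C/C(=O)N1[C@H](Cc2ccccc2)COC1=O | intermediate
30 | (4R)-4-benzyl-3-{[(1S,2R,6S)-6-(propan-2-yl)-2-(TBDPSO-methyl)cyclohex-3-en-1-yl]carbonyl}-1,3-oxazolidin-2-one | CC(C)[C@@H]1CC=C[C@@H](CO[Si](c2ccccc2)(c2ccccc2)C(C)(C)C)[C@H]1C(=O)N1[C@H](Cc2ccccc2)COC1=O | intermediate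
31 | (1S,2R,6S)-6-(propan-2-yl)-2-(TBDPSO-methyl)cyclohex-3-ene-1-carboxylic acid | CC(C)[C@@H]1CC=C[C@@H](CO[Si](c2ccccc2)(c2ccccc2)C(C)(C)C)[C@H]1C(=O)O | intermediate
32 | 4-iodo-2-(propan-2-yl)-8-(TBDPSO-methyl)-6-oxabicyclo[3.2.1]octan-7-one (ring O cis to carbonyl bridge; I trans to ring O; CH2OTBDPS syn to the lactone bridge; i-Pr trans to the carbonyl carbon) | CC(C)[C@@H]1C[C@H](I)[C@H]2OC(=O)[C@@H]1[C@@H]2CO[Si](c1ccccc1)(c1ccccc1)C(C)(C)C | intermediate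
33 | 2-(propan-2-yl)-8-(TBDPSO-methyl)-6-oxabicyclo[3.2.1]octan-7-one (configuration as in 32) | CC(C)[C@@H]1CC[C@H]2OC(=O)[C@@H]1[C@@H]2CO[Si](c1ccccc1)(c1ccccc1)C(C)(C)C | intermediate
34 | 2-(propan-2-yl)-8-(TBDPSO-methyl)-6-oxabicyclo[3.2.1]octan-7-ol (lactol; anomers) | CC(C)[C@@H]1CC[C@H]2OC(O)[C@@H]1[C@@H]2CO[Si](c1ccccc1)(c1ccccc1)C(C)(C)C | intermediate
35 | (1R,2R,3S,4S)-3-ethenyl-4-(propan-2-yl)-2-(TBDPSO-methyl)cyclohexan-1-ol | CC(C)[C@@H]1CC[C@@H](O)[C@@H](CO[Si](c2ccccc2)(c2ccccc2)C(C)(C)C)[C@H]1C=C | intermediate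
36 | (2R,3S,4S)-3-ethenyl-4-(propan-2-yl)-2-(TBDPSO-methyl)cyclohexan-1-one | CC(C)[C@@H]1CCC(=O)[C@@H](CO[Si](c2ccccc2)(c2ccccc2)C(C)(C)C)[C@H]1C=C | intermediate
37 | (1R,2R,3S,4S)-1-{[dimethyl(propan-2-yloxy)silyl]methyl}-3-ethenyl-4-(propan-2-yl)-2-(TBDPSO-methyl)cyclohexan-1-ol | CC(C)[C@@H]1CC[C@](O)(C[Si](C)(C)OC(C)C)[C@@H](CO[Si](c2ccccc2)(c2ccccc2)C(C)(C)C)[C@H]1C=C | intermediate (not isolated)
38 | (1R,2R,3S,4S)-3-ethenyl-1-(hydroxymethyl)-4-(propan-2-yl)-2-(TBDPSO-methyl)cyclohexan-1-ol | CC(C)[C@@H]1CC[C@](O)(CO)[C@@H](CO[Si](c2ccccc2)(c2ccccc2)C(C)(C)C)[C@H]1C=C | intermediate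
39 | (5R,6R,7S,8S)-7-ethenyl-2,2-dimethyl-8-(propan-2-yl)-6-(TBDPSO-methyl)-1,3-dioxaspiro[4.5]decane | CC(C)[C@@H]1CC[C@]2(COC(C)(C)O2)[C@@H](CO[Si](c2ccccc2)(c2ccccc2)C(C)(C)C)[C@H]1C=C | intermediate
40 | [(5R,6R,7S,8S)-7-ethenyl-2,2-dimethyl-8-(propan-2-yl)-1,3-dioxaspiro[4.5]decan-6-yl]methanol | CC(C)[C@@H]1CC[C@]2(COC(C)(C)O2)[C@@H](CO)[C@H]1C=C | intermediate
41 | (5R,6S,7S,8S)-7-ethenyl-2,2-dimethyl-8-(propan-2-yl)-1,3-dioxaspiro[4.5]decane-6-carboxylic acid | CC(C)[C@@H]1CC[C@]2(COC(C)(C)O2)[C@@H](C(=O)O)[C@H]1C=C | intermediate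
42 | secondary ozonide of 41 (1,2,4-trioxolan-3-yl in place of ethenyl) | CC(C)[C@@H]1CC[C@]2(COC(C)(C)O2)[C@@H](C(=O)O)[C@H]1C1OCOO1 | intermediate (not isolated)
43 | cis-fused hydroxy-γ-lactone (lactol form) of (5R,6S,7S,8S)-7-formyl-2,2-dimethyl-8-(propan-2-yl)-1,3-dioxaspiro[4.5]decane-6-carboxylic acid | CC(C)[C@@H]1CC[C@]2(COC(C)(C)O2)[C@H]2C(=O)OC(O)[C@@H]12 | intermediate
44 | tert-butyl 3-hydroxypropanoate | CC(C)(C)OC(=O)CCO | starting material
45 | dilithium dianion of tert-butyl 3-hydroxypropanoate | [Li+].[Li+].CC(C)(C)OC([O-])=CC[O-] | intermediate (not isolated)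
46 | (5R,6S,8S)-7-[3-tert-butoxy-1-hydroxy-2-(hydroxymethyl)-3-oxopropyl]-2,2-dimethyl-8-(propan-2-yl)-1,3-dioxaspiro[4.5]decane-6-carboxylic acid (ring centres as in 41; epimers in the side chain) | CC(C)[C@@H]1CC[C@]2(COC(C)(C)O2)[C@@H](C(=O)O)[C@H]1C(O)C(CO)C(=O)OC(C)(C)C | intermediate (not isolated)
47 | cis-fused γ-lactone of 46 (6-carboxyl closed onto the new secondary hydroxyl; epimers at the two new centres) | CC(C)[C@@H]1CC[C@]2(COC(C)(C)O2)[C@H]2C(=O)OC(C(CO)C(=O)OC(C)(C)C)[C@@H]12 | intermediate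
48 | (5R,6S,7R,8S)-7-[(1E)-3-tert-butoxy-2-(hydroxymethyl)-3-oxoprop-1-en-1-yl]-2,2-dimethyl-8-(propan-2-yl)-1,3-dioxaspiro[4.5]decane-6-carboxylic acid | CC(C)[C@@H]1CC[C@]2(COC(C)(C)O2)[C@@H](C(=O)O)[C@H]1/C=C(\CO)C(=O)OC(C)(C)C | intermediate
49 | mixed anhydride of 48 with 2-methyl-6-nitrobenzoic acid | CC(C)[C@@H]1CC[C@]2(COC(C)(C)O2)[C@@H](C(=O)OC(=O)c2c(C)cccc2[N+](=O)[O-])[C@H]1/C=C(\CO)C(=O)OC(C)(C)C | intermediate (not isolated)
50 | isopropylidene acetal of 51 (spiro-dioxolane on the 9-hydroxy/9-hydroxymethyl pair) | CC(C)[C@@H]1CC[C@]2(COC(C)(C)O2)[C@H]2C(=O)OCC(C(=O)OC(C)(C)C)=C[C@@H]12 | intermediate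
51 | tert-butyl (5aR,6S,9R,9aS)-9-hydroxy-9-(hydroxymethyl)-1-oxo-6-(propan-2-yl)-1,3,5a,6,7,8,9,9a-octahydro-2-benzoxepine-4-carboxylate | CC(C)[C@@H]1CC[C@](O)(CO)[C@H]2C(=O)OCC(C(=O)OC(C)(C)C)=C[C@@H]12 | intermediate
52 | mixed anhydride of 22 with 2,4,6-trichlorobenzoic acid | O=C(OC(=O)c1c(Cl)cc(Cl)cc1Cl)/C(=C/[C@H]1C=C(CO[Si](c2ccccc2)(c2ccccc2)C(C)(C)C)CC[C@H]1C(C)C)CO[Si](C)(C)C(C)(C)C | intermediate (not isolated)
53 | tert-butyl (5aR,6S,9R,9aS)-9-hydroxy-9-({[(2E)-2-(TBSO-methyl)-3-[(1R,6S)-6-(propan-2-yl)-3-(TBDPSO-methyl)cyclohex-2-en-1-yl]prop-2-enoyl]oxy}methyl)-1-oxo-6-(propan-2-yl)-1,3,5a,6,7,8,9,9a-octahydro-2-benzoxepine-4-carboxylate | CC(C)[C@@H]1CC[C@](O)(COC(=O)/C(=C/[C@H]2C=C(CO[Si](c3ccccc3)(c3ccccc3)C(C)(C)C)CC[C@H]2C(C)C)CO[Si](C)(C)C(C)(C)C)[C@H]2C(=O)OCC(C(=O)OC(C)(C)C)=C[C@@H]12 | intermediate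
54 | trimethylsilyl ester of 55 (tertiary O-SiMe3 and CO2SiMe3) | CC(C)[C@@H]1CC[C@](O[Si](C)(C)C)(COC(=O)/C(=C/[C@H]2C=C(CO[Si](c3ccccc3)(c3ccccc3)C(C)(C)C)CC[C@H]2C(C)C)CO[Si](C)(C)C(C)(C)C)[C@H]2C(=O)OCC(C(=O)O[Si](C)(C)C)=C[C@@H]12 | intermediate (not isolated)
55 | carboxylic acid of 53 with the 9-hydroxyl as trimethylsilyl ether | CC(C)[C@@H]1CC[C@](O[Si](C)(C)C)(COC(=O)/C(=C/[C@H]2C=C(CO[Si](c3ccccc3)(c3ccccc3)C(C)(C)C)CC[C@H]2C(C)C)CO[Si](C)(C)C(C)(C)C)[C@H]2C(=O)OCC(C(=O)O)=C[C@@H]12 | intermediate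
56 | (5aR,6S,9R,9aS)-9-hydroxy-9-({[(2E)-2-(hydroxymethyl)-3-[(1R,6S)-3-(hydroxymethyl)-6-(propan-2-yl)cyclohex-2-en-1-yl]prop-2-enoyl]oxy}methyl)-1-oxo-6-(propan-2-yl)-1,3,5a,6,7,8,9,9a-octahydro-2-benzoxepine-4-carboxylic acid | CC(C)[C@@H]1CC[C@](O)(COC(=O)/C(=C/[C@H]2C=C(CO)CC[C@H]2C(C)C)CO)[C@H]2C(=O)OCC(C(=O)O)=C[C@@H]12 | target

## Step count and risks

Total: 36 steps. Longest linear sequence: 21 steps (23 → 56 through steps 15, 16 and 18–36).

The three steps most likely to fail are steps 18, 30 and 11.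

Step 18 (Diels–Alder of the β-isopropyl imide 29 with dienyl ether 25). The dienophile is hindered and the allylic silyl ether must survive Et2AlCl at up to 0 °C. The fallback sets out from 25. An iminium-catalysed Diels–Alder reaction with commercial (E)-4-methylpent-2-enal and (5R)-5-benzyl-2,2,3-trimethylimidazolidin-4-one hydrochloride (20 mol %, MeCN/H2O, 0 °C → rt) gives (1S,2R,6S)-6-(propan-2-yl)-2-(TBDPSO-methyl)cyclohex-3-ene-1-carbaldehyde F1. Pinnick oxidation (NaClO2, NaH2PO4, 2-methylbut-2-ene, t-BuOH/H2O) then comes back to the route at 31, so steps 17–19 are bypassed.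

Step 30 (dianion aldol on the pseudo-acid 43). The lactol must ring-open under the basic conditions, and the aldehyde α-centre (C4a) could epimerise. The fallback sets out from 41, before ozonolysis. Esterification with commercial tert-butyl 2-(hydroxymethyl)prop-2-enoate (EDC·HCl, DMAP, CH2Cl2) gives 2-(tert-butoxycarbonyl)prop-2-en-1-yl (5R,6S,7S,8S)-7-ethenyl-2,2-dimethyl-8-(propan-2-yl)-1,3-dioxaspiro[4.5]decane-6-carboxylate F2. Ring-closing metathesis (second-generation Grubbs catalyst RuCl2(=CHPh)(H2IMes)(PCy3), toluene, 80 °C, high dilution) forms the C5=C6 bond and the seven-membered lactone in one operation. It comes back to the route at 50, so steps 29–32 are bypassed.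

Step 11 (dianion aldol on the β,γ-unsaturated aldehyde 15). The doubly activated α-hydrogen can be removed by the basic enolate, leading to epimerisation or conjugation. The fallback sets out from 15 and avoids basic enolates:
- The vinylaluminium reagent (i-Bu)2Al–C(=CH2)CO2Me (from methyl propiolate, i-Bu2AlH and HMPA in THF at 0 °C) adds to 15 to give methyl 2-{hydroxy[(1R,6S)-6-(propan-2-yl)-3-(TBDPSO-methyl)cyclohex-2-en-1-yl]methyl}prop-2-enoate F3.
- Acetylation (Ac2O, DMAP, pyridine) gives methyl 2-{acetoxy[(1R,6S)-6-(propan-2-yl)-3-(TBDPSO-methyl)cyclohex-2-en-1-yl]methyl}prop-2-enoate F4.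
- DABCO in THF at 60 °C transposes the acetate (SN2'–SN2' sequence) to methyl (2E)-2-(acetoxymethyl)-3-[(1R,6S)-6-(propan-2-yl)-3-(TBDPSO-methyl)cyclohex-2-en-1-yl]prop-2-enoate F5.
- K2CO3 in MeOH at 0 °C frees methyl (2E)-2-(hydroxymethyl)-3-[(1R,6S)-6-(propan-2-yl)-3-(TBDPSO-methyl)cyclohex-2-en-1-yl]prop-2-enoate F6.
- Silylation (t-BuMe2SiCl, imidazole) comes back to the route at 21.

## Further compounds

F1 | step 18 | (1S,2R,6S)-6-(propan-2-yl)-2-(TBDPSO-methyl)cyclohex-3-ene-1-carbaldehyde | CC(C)[C@@H]1CC=C[C@@H](CO[Si](c2ccccc2)(c2ccccc2)C(C)(C)C)[C@H]1C=O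
F2 | step 30 | 2-(tert-butoxycarbonyl)prop-2-en-1-yl (5R,6S,7S,8S)-7-ethenyl-2,2-dimethyl-8-(propan-2-yl)-1,3-dioxaspiro[4.5]decane-6-carboxylate | CC(C)[C@@H]1CC[C@]2(COC(C)(C)O2)[C@@H](C(=O)OCC(=C)C(=O)OC(C)(C)C)[C@H]1C=C
F3 | step 11 | methyl 2-{hydroxy[(1R,6S)-6-(propan-2-yl)-3-(TBDPSO-methyl)cyclohex-2-en-1-yl]methyl}prop-2-enoate | COC(=O)C(=C)C(O)[C@H]1C=C(CO[Si](c2ccccc2)(c2ccccc2)C(C)(C)C)CC[C@H]1C(C)C
F4 | step 11 | methyl 2-{acetoxy[(1R,6S)-6-(propan-2-yl)-3-(TBDPSO-methyl)cyclohex-2-en-1-yl]methyl}prop-2-enoate | COC(=O)C(=C)C(OC(C)=O)[C@H]1C=C(CO[Si](c2ccccc2)(c2ccccc2)C(C)(C)C)CC[C@H]1C(C)C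
F5 | step 11 | methyl (2E)-2-(acetoxymethyl)-3-[(1R,6S)-6-(propan-2-yl)-3-(TBDPSO-methyl)cyclohex-2-en-1-yl]prop-2-enoate | COC(=O)/C(=C/[C@H]1C=C(CO[Si](c2ccccc2)(c2ccccc2)C(C)(C)C)CC[C@H]1C(C)C)COC(C)=O
F6 | step 11 | methyl (2E)-2-(hydroxymethyl)-3-[(1R,6S)-6-(propan-2-yl)-3-(TBDPSO-methyl)cyclohex-2-en-1-yl]prop-2-enoate | COC(=O)/C(=C/[C@H]1C=C(CO[Si](c2ccccc2)(c2ccccc2)C(C)(C)C)CC[C@H]1C(C)C)CO
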